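The chroman is cut at C4a–C4 and O1–C2. The feature exploited is the three-carbon unit C2–C3–C4 that spans the arene carbon C4a and the ring oxygen O1 of the pyran ring (ring B). Written as a C2 ketone with a C3=C4 alkylidene, it lets phloroglucinol (ring A) act as a C,O-dinucleophile. One amine-catalysed operation forms both bonds, closes ring B as the C2 lactol and sets C4 and C3. Its precursor is an acyclic (E)-α-alkylidene ketone with two alkene-terminated arms, C14 coming from (R)-α-terpineol. C2 methylation, metathesis closure of the ten-membered ring C at C11=C12 and double formylation follow.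

Key step: step 9

Numbering used: chroman O1, C2 (methyl), C3, C4 (isobutyl), C4a, C5 to C8, C8a; ring C runs C2, C3, C9, C10, C11 (methyl), C12, C13, C14, C15, C16; C17 is the carbinol carbon on C14. The target is planned as 2R, 3S, 4S, 14R with an 11Z alkene (C2 methyl cis to the C3–C9 bond, C3 and C4 side chains trans).

The pseudoenantiomer of the cinchona amine in step 9 is chosen to direct the arene to the Si face of C4 (giving 4S).

Step 1
Reactants: 1 (R)-α-terpineol
Product: 2 triethylsilyl ether of (R)-α-terpineol
Conditions: Et3SiOTf, 2,6-lutidine, CH2Cl2, 0 °C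
Reagents that add atoms: triethylsilyl trifluoromethanesulfonate, CC[Si](CC)(CC)OS(=O)(=O)C(F)(F)F
Why: Silylation of the tertiary alcohol with a silyl triflate and a hindered base touches neither the alkene nor the stereocentre, and it masks the hydroxyl that would otherwise trap the aldehyde of step 2 as a lactol and the acid of step 4 as a lactone.

Step 2
Reactants: 2 triethylsilyl ether of (R)-α-terpineol
Product: 4 (3R)-6-oxo-3-[2-(triethylsilyloxy)propan-2-yl]heptanal, via secondary ozonide 3 (not isolated)
Conditions: O3, CH2Cl2, −78 °C; then PPh3, −78 °C → rt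
Reagents that add atoms: ozone, [O-][O+]=O
Why: Ozonolysis of the only alkene with reductive work-up of the ozonide should give the methyl ketone and the aldehyde, leaving the silyl ether and the stereocentre (not α to either carbonyl) untouched.

Step 3
Reactants: 4 (3R)-6-oxo-3-[2-(triethylsilyloxy)propan-2-yl]heptanal
Product: 5 (5R)-5-[2-(triethylsilyloxy)propan-2-yl]oct-7-en-2-one
Conditions: Ph3PCH3Br, KN(SiMe3)2, THF, 0 °C; then 4 (1.0 equiv ylide), −78 → 0 °C
Reagents that add atoms: methyltriphenylphosphonium bromide, C[P+](c1ccccc1)(c1ccccc1)c1ccccc1.[Br-]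
Why: Wittig methylenation with one equivalent of the unstabilised ylide at −78 °C should take the free, unhindered aldehyde much faster than the methyl ketone and so install the vinyl group (C12) chemoselectively.

Step 4
Reactants: 5 (5R)-5-[2-(triethylsilyloxy)propan-2-yl]oct-7-en-2-one
Product: 7 (4R)-4-[2-(triethylsilyloxy)propan-2-yl]hept-6-enoic acid, via tribromomethyl ketone 6 (not isolated)
Conditions: Br2, NaOH, H2O/1,4-dioxane, 0 °C; then aq citric acid to pH 4
Reagents that add atoms: sodium hydroxide, [Na+].[OH-]
Why: Haloform (Lieben) degradation, in which the methyl group is tribrominated through its enolate and hydroxide cleaves the tribromomethyl ketone to the carboxylate (the future C2), has precedent on methyl ketones carrying isolated alkenes, and the silyl ether is stable to cold aqueous base and to the mild acidification.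

Step 5
Reactants: 7 (4R)-4-[2-(triethylsilyloxy)propan-2-yl]hept-6-enoic acid
Product: 8 methyl (4R)-4-[2-(triethylsilyloxy)propan-2-yl]hept-6-enoate
Conditions: MeI, K2CO3, DMF, rt
Reagents that add atoms: iodomethane, CI
Why: SN2 O-alkylation of the potassium carboxylate should give the methyl ester without affecting the silyl ether or the alkene.

Step 6
Reactants: 9 5-bromo-2-methylpent-1-ene
Product: 10 diethyl (4-methylpent-4-en-1-yl)phosphonate
Conditions: P(OEt)3 (neat), 150 °C
Reagents that add atoms: triethyl phosphite, CCOP(OCC)OCC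
Why: Michaelis–Arbuzov reaction of the primary bromide is driven by loss of volatile bromoethane, and the 1,1-disubstituted alkene is inert.

Step 7
Reactants: 8 methyl (4R)-4-[2-(triethylsilyloxy)propan-2-yl]hept-6-enoate; 10 diethyl (4-methylpent-4-en-1-yl)phosphonate
Product: 12 diethyl {(9R)-2-methyl-6-oxo-9-[2-(triethylsilyloxy)propan-2-yl]dodeca-1,11-dien-5-yl}phosphonate (both C5 epimers), via lithiated phosphonate 11 (not isolated)
Conditions: 10 (2.2 equiv), n-BuLi (2.1 equiv), THF, −78 °C; then 8, −78 → 0 °C; aq NH4Cl
Reagents that add atoms: none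
Why: Claisen-type acylation of an α-lithio phosphonate by an ester (Corey–Kwiatkowski) forms the C2–C3 bond, and the second equivalent of 11 deprotonates the β-ketophosphonate as it forms, which prevents over-addition; the phosphonate-bearing carbon needs no stereocontrol.

Step 8
Reactants: 12 β-ketophosphonate; 13 isovaleraldehyde
Product: 14 (9R)-2-methyl-5-[(E)-3-methylbutylidene]-9-[2-(triethylsilyloxy)propan-2-yl]dodeca-1,11-dien-6-one
Conditions: Ba(OH)2 (activated), THF/H2O 40:1, rt
Reagents that add atoms: none
Why: Horner–Wadsworth–Emmons olefination under Ba(OH)2 conditions tolerates the enolisable aldehyde, and elimination through the less congested oxaphosphetane should place the isobutyl-bearing carbon trans to the acyl group (E), any Z isomer being removed by chromatography.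

Step 9
Reactants: 14 (E)-alkylidene ketone; 15 phloroglucinol
Product: 17 (2R,3S,4S)-4-isobutyl-3-(3-methylbut-3-en-1-yl)-2-{(3R)-3-[2-(triethylsilyloxy)propan-2-yl]hex-5-en-1-yl}chromane-2,5,7-triol, via ring-opened ketone adduct 16 (not isolated)
Conditions: 15 (3 equiv), 9-amino-9-deoxy-epi-quinidine or 9-amino-9-deoxy-epi-quinine (20 mol%, the appropriate pseudoenantiomer for 4S), CF3CO2H (40 mol%), THF, 40 °C
Reagents that add atoms: none
Why: The primary amine condenses with the C2 ketone of 14 to an iminium ion, phloroglucinol attacks C4 through a ring carbon and rearomatises, and the resulting enamine is protonated at C3 and hydrolysed to ketone 16, whose ortho phenol then adds to C2. The closest known reaction type is the primary-amine-catalysed Friedel–Crafts conjugate addition and hemiketalisation of naphthols and activated phenols with enones to 2-hydroxychromans, together with cinchona-amine iminium activation of α-branched enones for heteroatom nucleophiles; an acyclic α,β-dialkyl enone is a demanding member of this class. Ring B closes by 6-exo-trig attack of the phenol oxygen on the C2 carbonyl, and this lactol formation withdraws the adduct from the retro-Michael equilibrium. C4 (S) is set by the catalyst, whose bicyclic framework shields one face of the iminium ion so that the arene arrives on the Si face; C3 (S) is set thermodynamically, being epimerisable through the enamine or enol of 16 and settling trans to the isobutyl group with both side chains equatorial; C2 (R, axial hydroxyl) follows the anomeric preference and is replaced in step 10. The step needs a single C-alkylation: the three free ring carbons of 15 are equivalent, its carbon nucleophilicity exceeds that of its oxygens, an excess of 15 suppresses a second alkylation, and the remote C14 centre leaves facial control to the catalyst.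

Step 10
Reactants: 17 lactol
Product: 18 (2R,3S,4S)-4-isobutyl-2-methyl-3-(3-methylbut-3-en-1-yl)-2-{(3R)-3-[2-(triethylsilyloxy)propan-2-yl]hex-5-en-1-yl}chromane-5,7-diol
Conditions: AlMe3 (6 equiv), CH2Cl2, −78 → 0 °C; aq KNaC4H4O6 (potassium sodium tartrate)
Reagents that add atoms: trimethylaluminium, C[Al](C)C
Why: In this Lewis-acid-mediated substitution of a cyclic hemiketal (C-glycosidation type) the C2 aluminate should ionise to the aryl oxocarbenium ion and receive methyl axially on the half-chair with pseudo-equatorial C3 and C4 chains, on the face opposite the isobutyl group, which gives 2R with methyl cis to the C3 chain; the silyl ether and the alkenes are inert to AlMe3 at this temperature.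

Step 11
Reactants: 18 2-methylchroman diene
Product: 19 (2R,3S,4S,14R,11Z)-tricyclic chroman-5,7-diol with ring C closed (C17 triethylsilyl ether)
Conditions: second-generation Grubbs catalyst RuCl2(=CHPh)(H2IMes)(PCy3) (15 mol%), toluene (1 mM), 80 °C
Reagents that add atoms: none
Why: In this ring-closing metathesis at high dilution the catalyst should load on the vinyl group and close onto the 1,1-disubstituted alkene, helped by the trans-diequatorial C2 and C3 arms of the rigid chroman and driven by loss of ethylene, and the strain of an E trisubstituted alkene in a ten-membered ring makes the ring-cis Z isomer the favoured product; free phenols and the silyl ether are tolerated.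

Step 12
Reactants: 19 tricyclic chroman-5,7-diol
Product: 21 6,8-dicarbaldehyde of 19 (C17 triethylsilyl ether), via C6 monoaldehyde 20 (not isolated)
Conditions: MgCl2 (6 equiv), Et3N (12 equiv), (CH2O)n (20 equiv), THF, reflux; then 1 M aq HCl, 0 °C
Reagents that add atoms: paraformaldehyde (formaldehyde units), C=O
Why: Magnesium-phenoxide-directed ortho-formylation (Casnati–Skattebøl reaction) carried through twice should deliver formaldehyde to the free ortho carbons C6 and C8 and oxidise each hydroxymethyl intermediate by hydride transfer to a second formaldehyde, under basic conditions that spare the alkene, the silyl ether and all stereocentres.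

Step 13
Reactants: 21 6,8-dicarbaldehyde silyl ether
Product: 22 CNP0570248.1
Conditions: HF·pyridine, pyridine, THF, 0 °C → rt
Reagents that add atoms: none
Why: Fluoride-induced cleavage of the tertiary triethylsilyl ether, driven by the Si–F bond, under buffered conditions should leave the salicylaldehyde units, the Z alkene and the stereocentres untouched and release the target.

Compound list
1 | (R)-α-terpineol | CC1=CC[C@@H](CC1)C(C)(C)O | starting material
2 | triethylsilyl ether of (R)-α-terpineol | CC1=CC[C@@H](CC1)C(C)(C)O[Si](CC)(CC)CC | intermediate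
3 | secondary ozonide of 2 (1,2,4-trioxolane across the former C=C, formed in situ) | CC12CC[C@@H](C(C)(C)O[Si](CC)(CC)CC)CC(OO1)O2 | intermediate
4 | (3R)-6-oxo-3-[2-(triethylsilyloxy)propan-2-yl]heptanal | O=CC[C@H](C(C)(C)O[Si](CC)(CC)CC)CCC(C)=O | intermediate
5 | (5R)-5-[2-(triethylsilyloxy)propan-2-yl]oct-7-en-2-one | C=CC[C@H](C(C)(C)O[Si](CC)(CC)CC)CCC(C)=O | intermediate
6 | (5R)-1,1,1-tribromo-5-[2-(triethylsilyloxy)propan-2-yl]oct-7-en-2-one (formed in situ) | C=CC[C@H](C(C)(C)O[Si](CC)(CC)CC)CCC(=O)C(Br)(Br)Br | intermediate
7 | (4R)-4-[2-(triethylsilyloxy)propan-2-yl]hept-6-enoic acid | C=CC[C@H](C(C)(C)O[Si](CC)(CC)CC)CCC(=O)O | intermediate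
8 | methyl (4R)-4-[2-(triethylsilyloxy)propan-2-yl]hept-6-enoate | C=CC[C@H](C(C)(C)O[Si](CC)(CC)CC)CCC(=O)OC | intermediate
9 | 5-bromo-2-methylpent-1-ene | C=C(C)CCCBr | starting material
10 | diethyl (4-methylpent-4-en-1-yl)phosphonate | C=C(C)CCCP(=O)(OCC)OCC | intermediate
11 | diethyl (1-lithio-4-methylpent-4-en-1-yl)phosphonate (formed in situ) | [Li]C(CCC(C)=C)P(=O)(OCC)OCC | intermediate
12 | diethyl {(9R)-2-methyl-6-oxo-9-[2-(triethylsilyloxy)propan-2-yl]dodeca-1,11-dien-5-yl}phosphonate (both C5 epimers) | C=CC[C@H](C(C)(C)O[Si](CC)(CC)CC)CCC(=O)C(CCC(C)=C)P(=O)(OCC)OCC | intermediate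
13 | isovaleraldehyde (3-methylbutanal) | CC(C)CC=O | starting material
14 | (9R)-2-methyl-5-[(E)-3-methylbutylidene]-9-[2-(triethylsilyloxy)propan-2-yl]dodeca-1,11-dien-6-one | C=CC[C@H](C(C)(C)O[Si](CC)(CC)CC)CCC(=O)/C(CCC(C)=C)=C/CC(C)C | intermediate
15 | phloroglucinol (benzene-1,3,5-triol) | Oc1cc(O)cc(O)c1 | starting material
16 | (5S,9R)-2-methyl-5-[(1S)-3-methyl-1-(2,4,6-trihydroxyphenyl)butyl]-9-[2-(triethylsilyloxy)propan-2-yl]dodeca-1,11-dien-6-one (ring-opened adduct, formed in situ) | C=CC[C@H](C(C)(C)O[Si](CC)(CC)CC)CCC(=O)[C@@H](CCC(C)=C)[C@H](CC(C)C)c1c(O)cc(O)cc1O | intermediate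
17 | (2R,3S,4S)-4-isobutyl-3-(3-methylbut-3-en-1-yl)-2-{(3R)-3-[2-(triethylsilyloxy)propan-2-yl]hex-5-en-1-yl}chromane-2,5,7-triol | C=CC[C@H](C(C)(C)O[Si](CC)(CC)CC)CC[C@@]1(O)Oc2cc(O)cc(O)c2[C@@H](CC(C)C)[C@@H]1CCC(C)=C | intermediate
18 | (2R,3S,4S)-4-isobutyl-2-methyl-3-(3-methylbut-3-en-1-yl)-2-{(3R)-3-[2-(triethylsilyloxy)propan-2-yl]hex-5-en-1-yl}chromane-5,7-diol | C=CC[C@H](C(C)(C)O[Si](CC)(CC)CC)CC[C@@]1(C)Oc2cc(O)cc(O)c2[C@@H](CC(C)C)[C@@H]1CCC(C)=C | intermediate
19 | (2R,3S,4S,14R,11Z)-tricycle: 5,7-dihydroxychroman trans-fused at C2–C3 to ten-membered ring C; C2 methyl, C4 isobutyl, C11 methyl, C14 2-(triethylsilyloxy)propan-2-yl | C/C1=C/C[C@H](C(C)(C)O[Si](CC)(CC)CC)CC[C@@]2(C)Oc3cc(O)cc(O)c3[C@@H](CC(C)C)[C@@H]2CC1 | intermediate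
20 | 6-carbaldehyde of 19 (formed in situ) | C/C1=C/C[C@H](C(C)(C)O[Si](CC)(CC)CC)CC[C@@]2(C)Oc3cc(O)c(C=O)c(O)c3[C@@H](CC(C)C)[C@@H]2CC1 | intermediate
21 | 6,8-dicarbaldehyde of 19 (C17 triethylsilyl ether of the target) | C/C1=C/C[C@H](C(C)(C)O[Si](CC)(CC)CC)CC[C@@]2(C)Oc3c(C=O)c(O)c(C=O)c(O)c3[C@@H](CC(C)C)[C@@H]2CC1 | intermediate
22 | CNP0570248.1 | C/C1=C/C[C@H](C(C)(C)O)CC[C@@]2(C)Oc3c(C=O)c(O)c(C=O)c(O)c3[C@@H](CC(C)C)[C@@H]2CC1 | target

Total step count: 13. Longest linear sequence: 12 steps (1 → 22 through steps 1–5 and 7–13; step 6 is a one-step side branch).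

Steps most likely to fail

Step 9. Iminium formation at the congested α-branched ketone may be too slow. The enone geometry may scramble through a dienamine and erode facial selectivity at C4. Equilibration at C3 may stay incomplete, or the arene may be alkylated twice. The fallback sets out again from 14 and 15 and gives up catalyst control. Sc(OTf)3 (10 mol%) in MeCN at 0 °C → rt would activate the enone carbonyl directly for the same Friedel–Crafts addition and lactol closure, a known reaction of phloroglucinols with enones. Because C14 is already in place, the two products are diastereomers, and 17 would be separated by chromatography from the (2S,3R,4R)-lactol diastereomer F1. The route is rejoined at 17.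

Step 11. The vinyl groups may oligomerise by cross-metathesis, the 1,1-disubstituted alkene may be reluctant to enter the ring closure, or the alkenes may migrate. The fallback sets out from 18 and closes ring C by carbonyl coupling instead. Silylation of both phenols (t-BuMe2SiCl, imidazole, DMF) would give the 5,7-bis(tert-butyldimethylsilyl) ether F2. OsO4 (cat.) and NaIO4 with 2,6-lutidine in dioxane–water would cleave both terminal alkenes to the C12 aldehyde C11 methyl ketone F3. Intramolecular McMurry coupling with low-valent titanium (TiCl3(DME)1.5, Zn–Cu couple, DME, reflux, slow addition) would close the ring as the silylated Z cycloalkene F4, from which any silylated E cycloalkene F5 would be separated. KHF2 in MeOH would then remove only the two aryl silyl ethers, and the route is rejoined at 19.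

Step 10. The aluminium hemiketalate may open to the ketone and undergo unselective 1,2-addition, the oxocarbenium ion may lose a proton to give a 4H-chromene, or the electron-rich arene may self-condense. The fallback sets out from 17 and accepts the open form. MeMgBr with CeCl3 (excess) in THF at −78 → 0 °C would add to the ring-opened ketone to give the tertiary carbinol F6. Acid-mediated cyclodehydration (Amberlyst 15, CH2Cl2, 0 °C), the classical closure of 2,2-dialkylchromans by phenol capture of a tertiary cation, would then give 18. Here C2 is set in the ring closure and not by axial delivery, so 18 would have to be separated from the C2 epimer F7. The route is rejoined at 18.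

Further compounds
F1 | step 9 | (2S,3R,4R)-lactol diastereomer of 17 | C=CC[C@H](C(C)(C)O[Si](CC)(CC)CC)CC[C@]1(O)Oc2cc(O)cc(O)c2[C@H](CC(C)C)[C@H]1CCC(C)=C
F2 | step 11 | 5,7-bis(tert-butyldimethylsilyl) ether of 18 | C=CC[C@H](C(C)(C)O[Si](CC)(CC)CC)CC[C@@]1(C)Oc2cc(O[Si](C)(C)C(C)(C)C)cc(O[Si](C)(C)C(C)(C)C)c2[C@@H](CC(C)C)[C@@H]1CCC(C)=C
F3 | step 11 | C12 aldehyde C11 methyl ketone from F2 | O=CC[C@H](C(C)(C)O[Si](CC)(CC)CC)CC[C@@]1(C)Oc2cc(O[Si](C)(C)C(C)(C)C)cc(O[Si](C)(C)C(C)(C)C)c2[C@@H](CC(C)C)[C@@H]1CCC(C)=O
F4 | step 11 | 5,7-bis(tert-butyldimethylsilyl) ether of 19 (Z cycloalkene) | C/C1=C/C[C@H](C(C)(C)O[Si](CC)(CC)CC)CC[C@@]2(C)Oc3cc(O[Si](C)(C)C(C)(C)C)cc(O[Si](C)(C)C(C)(C)C)c3[C@@H](CC(C)C)[C@@H]2CC1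
F5 | step 11 | E isomer of F4 | C/C1=C\C[C@H](C(C)(C)O[Si](CC)(CC)CC)CC[C@@]2(C)Oc3cc(O[Si](C)(C)C(C)(C)C)cc(O[Si](C)(C)C(C)(C)C)c3[C@@H](CC(C)C)[C@@H]2CC1
F6 | step 10 | ring-opened tertiary carbinol (C2 methyl carbinol, both C2 epimers) | C=CC[C@H](C(C)(C)O[Si](CC)(CC)CC)CCC(C)(O)[C@@H](CCC(C)=C)[C@H](CC(C)C)c1c(O)cc(O)cc1O
F7 | step 10 | C2 epimer of 18 | C=CC[C@H](C(C)(C)O[Si](CC)(CC)CC)CC[C@]1(C)Oc2cc(O)cc(O)c2[C@@H](CC(C)C)[C@@H]1CCC(C)=C
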